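## Plan

- **Cuts** (ring A locants: C1 OMe, C2 CH3, C3 OH, C4 acetyl, C5 OH, C6 bridge). The bridge CH2–ring B bond goes first, then the bridge CH2–C6 bond and the prenyl–ring B bond, which returns ring B to phloroacetophenone. Last, ring A is cut at the two ring bonds C3–C4 and C5–C6.
- **Enabling feature.** Ring A carries oxygen on C1, C3 and C5, with only the C1 oxygen methylated, and CH3, acetyl and the bridge on C2, C4 and C6. The run C6–C1(OMe)–C2(CH3)–C3(O) is the four carbons of a cyclobutenone, and C5(O)–C4(acetyl) is the two carbons of an ynol ether. The three oxygens therefore arrive differentiated, and C6 is the only ring CH.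
- **Forward order.** The four-membered ring forms by ketene–alkyne [2+2] addition, then ring A by benzannulation. Unmasking and aminomethylation at C6 follow, and purchased, C-prenylated ring B is joined last through the ortho-quinone methide of ring A.
- **Stereochemistry.** The target has no stereocentre and no stereogenic double bond. The one centre of the cyclobutenone is racemic and vanishes on aromatisation.

Key step: step 5

Assumption: methoxyethyne is taken as not purchasable in useful amounts and is made. It is handled only as a cold ether solution because of its volatility.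

## Route

Step 1
Reactants: 1 2-chloro-1,1-dimethoxyethane
Product: 3 methoxyethyne, via sodium methoxyethynide 2 (not isolated)
Conditions: NaNH2 (3.2 equiv), liq. NH3, −33 °C; NH3 evaporated; cold sat. aq NaCl; distilled into Et2O at −30 °C
Reagents that add atoms: none
Why: Double amide-induced 1,2-elimination of a β-chloro acetal (loss of MeOH, then of HCl) is the standard preparation of 1-alkoxyalkynes, and the third equivalent of base holds the product as acetylide 2 until the cold aqueous quench.

Step 2
Reactants: 3 methoxyethyne; 4 propanoyl chloride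
Product: 6 (±)-3-methoxy-4-methylcyclobut-2-en-1-one, via methylketene 5 (not isolated)
Conditions: Et3N (1.1 equiv), Et2O, 0 °C → rt; 4 added slowly to excess 3
Reagents that add atoms: none
Why: In this ketene–alkoxyalkyne [2+2] cycloaddition the carbonyl carbon of 5 (from dehydrochlorination of 4) bonds to the nucleophilic CH terminus of 3 and its CH(CH3) carbon bonds to the C–OMe carbon, which fixes OMe at C3 and CH3 at C4; the single stereocentre forms racemic and is of no consequence.

Step 3
Reactants: 7 ethyl 2-oxopropanoate (ethyl pyruvate)
Product: 8 ethyl 2-methyl-1,3-dioxolane-2-carboxylate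
Conditions: HOCH2CH2OH (1.2 equiv), p-TsOH·H2O (cat.), PhMe, reflux, Dean–Stark
Reagents that add atoms: ethane-1,2-diol, OCCO
Why: Acid-catalysed ketalisation with azeotropic removal of water should go cleanly because the ketone of an α-keto ester is strongly electrophilic and the ester is a spectator.

Step 4
Reactants: 8 ethyl 2-methyl-1,3-dioxolane-2-carboxylate
Product: 11 2-methyl-2-{[tri(propan-2-yl)silyl]oxyethynyl}-1,3-dioxolane, via lithium dibromoenolate 9 (not isolated), via lithium ynolate 10 (not isolated)
Conditions: CH2Br2, lithium 2,2,6,6-tetramethylpiperidide (2.2 equiv), THF, −78 °C; n-BuLi, −78 °C → rt; iPr3SiCl, −78 → 0 °C; aq NaHCO3 work-up, Et3N-deactivated silica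
Reagents that add atoms: dibromomethane, BrCBr; chlorotri(propan-2-yl)silane, CC(C)[Si](Cl)(C(C)C)C(C)C
Why: This is a Kowalski ester homologation stopped at the ynolate: acylation of LiCHBr2 gives enolate 9, bromine–lithium exchange triggers the 1,2-shift of the dioxolanyl carbon to give 10, and the bulky silyl halide reacts at oxygen; the chloride is preferred to the triflate so that no strong Lewis acid meets the propargylic ketal.

Step 5
Reactants: 6 (±)-3-methoxy-4-methylcyclobut-2-en-1-one; 11 2-methyl-2-{[tri(propan-2-yl)silyl]oxyethynyl}-1,3-dioxolane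
Product: 16 3-methoxy-2-methyl-6-(2-methyl-1,3-dioxolan-2-yl)-5-{[tri(propan-2-yl)silyl]oxy}phenol, via methoxyvinylketene 12 (not isolated), via vinylcyclobutenone 13 (not isolated), via dienylketene 14 (not isolated), via cyclohexadienone 15 (not isolated)
Conditions: 11 (1.3 equiv), PhMe (0.4 M), Ar, base-washed sealed tube, 110 °C, then 140 °C
Reagents that add atoms: none
Why: This is a Danheiser benzannulation in its siloxyalkyne version: conrotatory 4π opening of 6, with the C4 methyl turning outward, gives vinylketene 12, whose ketene C=C adds [2+2] to 11 so that the electrophilic carbonyl carbon bonds to the dioxolane-bearing alkyne carbon and the ketene CH bonds to the C–OSi carbon (13). A second 4π opening of 13 gives dienylketene 14, and ring A closes by disrotatory 6π electrocyclisation between the ketene carbon and the CH(CH3) terminus (restoring the bond lost in the first opening) to dienone 15, which enolises to phenol 16. The closest known reactions are the unions of alkyl-substituted cyclobutenones with triisopropylsilyl ynol ethers to give resorcinol monosilyl ethers; opening of an oxygen-substituted cyclobutenone such as 6 is the same event that every adduct of type 13 undergoes in those reactions, although 6, a vinylogous ester, is expected to need the upper end of the usual temperature range. No stereocentre is created in 16, since the racemic centres of 6, 13 and 15 are erased by aromatisation. The step needs regioselectivity in the [2+2] addition and [2+2] rather than [4+2] periselectivity; the first is secured by the polarisation of the ynol ether (the oxygen lone pair makes the remote carbon nucleophilic) matched to the ketene carbonyl carbon, and the second is the normal behaviour of vinylketenes toward electron-rich alkynes. The result is the masked acetyl between OH and OSi, CH3 between OH and OMe, and one ring CH between OSi and OMe.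

Step 6
Reactants: 16 3-methoxy-2-methyl-6-(2-methyl-1,3-dioxolan-2-yl)-5-{[tri(propan-2-yl)silyl]oxy}phenol
Product: 18 1-(2,6-dihydroxy-4-methoxy-3-methylphenyl)ethan-1-one, via resorcinol ketal 17 (not isolated)
Conditions: Bu4NF (1.1 equiv), THF, 0 °C; then 1 M aq HCl, rt
Reagents that add atoms: water, O
Why: Fluoride cleavage of the aryl silyl ether is followed in the same flask by acid hydrolysis of a ketal that two ortho oxygen donors make very labile, and the released ketone is stabilised by hydrogen bonding to the flanking OH groups.

Step 7
Reactants: 18 1-(2,6-dihydroxy-4-methoxy-3-methylphenyl)ethan-1-one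
Product: 19 1-{3-[(dimethylamino)methyl]-2,6-dihydroxy-4-methoxy-5-methylphenyl}ethan-1-one
Conditions: 37% aq CH2O and 40% aq Me2NH (premixed, 1.5 equiv each), EtOH, 0 °C → rt; 18 added last
Reagents that add atoms: formaldehyde, C=O; dimethylamine, CNC
Why: In this phenol Mannich reaction the only ring CH lies ortho to OH and OMe and para to the second OH, so there is no regiochemical choice; the excess of premixed aminomethylating agent should suppress diarylmethane formation, and the acetyl CH3 is inert without acid.

Step 8
Reactants: 20 1-(2,4,6-trihydroxyphenyl)ethan-1-one (phloroacetophenone)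
Product: 21 1-[2,4,6-trihydroxy-3-(3-methylbut-2-en-1-yl)phenyl]ethan-1-one
Conditions: prenyl bromide (0.9 equiv), KOH, H2O, 0 °C → rt; acidify; chromatography
Reagents that add atoms: 1-bromo-3-methylbut-2-ene (prenyl bromide), CC(C)=CCBr
Why: This is C-alkylation of a phloroglucinol-type phenolate, for which the protic medium favours carbon over oxygen attack and the sub-stoichiometric bromide limits a second prenylation.

Step 9
Reactants: 19 1-{3-[(dimethylamino)methyl]-2,6-dihydroxy-4-methoxy-5-methylphenyl}ethan-1-one; 21 1-[2,4,6-trihydroxy-3-(3-methylbut-2-en-1-yl)phenyl]ethan-1-one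
Product: 23 mallotojaponin, via ortho-quinone methide 22 (not isolated)
Conditions: 21 (1.2 equiv), 1,4-dioxane, 100 °C, slow Ar sparge to carry off Me2NH
Reagents that add atoms: none
Why: Thermal elimination of Me2NH from the ortho-hydroxybenzylamine gives ortho-quinone methide 22, which is taken up in a conjugate Friedel–Crafts alkylation by the only free ring carbon of 21, the established way to unsymmetrical methylene-bridged acylphloroglucinols; the neutral medium spares the prenyl group from chroman formation.

## Compound list

1 | 2-chloro-1,1-dimethoxyethane | COC(CCl)OC | starting material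
2 | sodium methoxyethynide | [Na+].[C-]#COC | intermediate
3 | methoxyethyne | C#COC | intermediate
4 | propanoyl chloride | CCC(Cl)=O | starting material
5 | methylketene (prop-1-en-1-one) | CC=C=O | intermediate
6 | (±)-3-methoxy-4-methylcyclobut-2-en-1-one | COC1=CC(=O)C1C | intermediate
7 | ethyl 2-oxopropanoate | CCOC(=O)C(C)=O | starting material
8 | ethyl 2-methyl-1,3-dioxolane-2-carboxylate | CCOC(=O)C1(C)OCCO1 | intermediate
9 | lithium 2,2-dibromo-1-(2-methyl-1,3-dioxolan-2-yl)ethen-1-olate | [Li+].[O-]C(=C(Br)Br)C1(C)OCCO1 | intermediate
10 | lithium (2-methyl-1,3-dioxolan-2-yl)ethynolate | [Li+].[O-]C#CC1(C)OCCO1 | intermediate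
11 | 2-methyl-2-{[tri(propan-2-yl)silyl]oxyethynyl}-1,3-dioxolane | CC1(C#CO[Si](C(C)C)(C(C)C)C(C)C)OCCO1 | intermediate
12 | (3Z)-3-methoxypenta-1,3-dien-1-one (CH3 trans to the ketene chain) | C/C=C(OC)/C=C=O | intermediate
13 | (±)-4-[(1Z)-1-methoxyprop-1-en-1-yl]-2-(2-methyl-1,3-dioxolan-2-yl)-3-{[tri(propan-2-yl)silyl]oxy}cyclobut-2-en-1-one | O=C1C(C2(C)OCCO2)=C(O[Si](C(C)C)(C(C)C)C(C)C)C1/C(OC)=C/C | intermediate
14 | (3E,5Z)-5-methoxy-2-(2-methyl-1,3-dioxolan-2-yl)-3-{[tri(propan-2-yl)silyl]oxy}hepta-1,3,5-trien-1-one (ketene carbon and methoxypropenyl group cis on the central C=C) | O=C=C(C1(C)OCCO1)/C(O[Si](C(C)C)(C(C)C)C(C)C)=C\C(OC)=C\C | intermediate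
15 | (±)-5-methoxy-6-methyl-2-(2-methyl-1,3-dioxolan-2-yl)-3-{[tri(propan-2-yl)silyl]oxy}cyclohexa-2,4-dien-1-one | O=C1C(C2(C)OCCO2)=C(O[Si](C(C)C)(C(C)C)C(C)C)C=C(OC)C1C | intermediate
16 | 3-methoxy-2-methyl-6-(2-methyl-1,3-dioxolan-2-yl)-5-{[tri(propan-2-yl)silyl]oxy}phenol | COc1cc(O[Si](C(C)C)(C(C)C)C(C)C)c(C2(C)OCCO2)c(O)c1C | intermediate
17 | 5-methoxy-4-methyl-2-(2-methyl-1,3-dioxolan-2-yl)benzene-1,3-diol | COc1cc(O)c(C2(C)OCCO2)c(O)c1C | intermediate
18 | 1-(2,6-dihydroxy-4-methoxy-3-methylphenyl)ethan-1-one | COc1cc(O)c(C(C)=O)c(O)c1C | intermediate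
19 | 1-{3-[(dimethylamino)methyl]-2,6-dihydroxy-4-methoxy-5-methylphenyl}ethan-1-one | COc1c(C)c(O)c(C(C)=O)c(O)c1CN(C)C | intermediate
20 | 1-(2,4,6-trihydroxyphenyl)ethan-1-one | CC(=O)c1c(O)cc(O)cc1O | starting material
21 | 1-[2,4,6-trihydroxy-3-(3-methylbut-2-en-1-yl)phenyl]ethan-1-one | CC(=O)c1c(O)cc(O)c(CC=C(C)C)c1O | intermediate
22 | 2-acetyl-3-hydroxy-5-methoxy-4-methyl-6-methylidenecyclohexa-2,4-dien-1-one | C=C1C(=O)C(C(C)=O)=C(O)C(C)=C1OC | intermediate
23 | mallotojaponin, 1-{3-[(3-acetyl-2,4-dihydroxy-6-methoxy-5-methylphenyl)methyl]-2,4,6-trihydroxy-5-(3-methylbut-2-en-1-yl)phenyl}ethan-1-one | COc1c(C)c(O)c(C(C)=O)c(O)c1Cc1c(O)c(CC=C(C)C)c(O)c(C(C)=O)c1O | target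

## Step count and risks

Total step count: 9.
Longest linear sequence: 6 steps (1, 2, 5, 6, 7, 9). The branch 3, 4, 5, 6, 7, 9 is equally long.

**Step 5.** The vinylogous-ester stabilisation of 6 may push its first ring opening to a temperature at which 11 isomerises by silyl migration or ionises at the ketal before it is captured. The tertiary dioxolanyl carbon may also slow the [2+2] addition. The fallback sets out from 11 and comes back at 16. It releases the same vinylketene by 1,4-dehydrochlorination at room temperature instead of by ring opening.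
- Purchased methyl 3-oxopentanoate F1 is converted with HC(OMe)3 and catalytic H2SO4 in MeOH into methyl (2E)-3-methoxypent-2-enoate F2.
- This is saponified (LiOH, aq THF, careful acidification) to (2E)-3-methoxypent-2-enoic acid F3.
- The acid is turned with (COCl)2 and catalytic DMF into (2E)-3-methoxypent-2-enoyl chloride F4.
- Slow addition of F4 to 11 and Et3N in toluene should generate 12 and from it adduct 13. That adduct then needs only the gentler heating usual for siloxy-substituted vinylcyclobutenones to pass through 14 and 15 to 16.

**Step 4.** The 1,2-shift of an electron-poor, tertiary ketal carbon may be sluggish, and the ester-derived intermediates may be consumed by the excess alkyllithium. The fallback sets out from 8 and comes back at 11. It builds the alkyne first and introduces the oxygen afterwards, so no carbon migration is needed.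
- Reduction with i-Bu2AlH (CH2Cl2, −78 °C) gives 2-methyl-1,3-dioxolane-2-carbaldehyde F5.
- Ohira–Bestmann homologation (dimethyl (1-diazo-2-oxopropyl)phosphonate, K2CO3, MeOH) gives 2-ethynyl-2-methyl-1,3-dioxolane F6.
- n-BuLi converts this into lithium (2-methyl-1,3-dioxolan-2-yl)ethynide F7.
- Oxidation of the acetylide with t-BuOOLi (from t-BuOOH and LiN(SiMe3)2) in THF gives ynolate 10, which is silylated with iPr3SiCl to 11.

**Step 2.** Amine-promoted dimerisation of the monoalkylketene may outrun its capture, and the volatile alkyne may be lost. The fallback sets out from 3 and comes back at 6. It uses a more electrophilic ketene that dimerises less readily.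
- Purchased 2-chloropropanoyl chloride F8 and Et3N give chloro(methyl)ketene F9.
- This ketene adds to 3 with the same orientation to give (±)-4-chloro-3-methoxy-4-methylcyclobut-2-en-1-one F10.
- Reductive dechlorination with zinc dust in AcOH–TMEDA–EtOH (0 °C → rt) then delivers 6.

## Further compounds

F1 | step 5 | methyl 3-oxopentanoate (purchased) | CCC(=O)CC(=O)OC
F2 | step 5 | methyl (2E)-3-methoxypent-2-enoate | CC/C(OC)=C\C(=O)OC
F3 | step 5 | (2E)-3-methoxypent-2-enoic acid | CC/C(OC)=C\C(=O)O
F4 | step 5 | (2E)-3-methoxypent-2-enoyl chloride | CC/C(OC)=C\C(=O)Cl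
F5 | step 4 | 2-methyl-1,3-dioxolane-2-carbaldehyde | CC1(C=O)OCCO1
F6 | step 4 | 2-ethynyl-2-methyl-1,3-dioxolane | CC1(C#C)OCCO1
F7 | step 4 | lithium (2-methyl-1,3-dioxolan-2-yl)ethynide | [Li+].[C-]#CC1(C)OCCO1
F8 | step 2 | 2-chloropropanoyl chloride (purchased, racemic) | CC(Cl)C(Cl)=O
F9 | step 2 | chloro(methyl)ketene (2-chloroprop-1-en-1-one) | CC(Cl)=C=O
F10 | step 2 | (±)-4-chloro-3-methoxy-4-methylcyclobut-2-en-1-one | COC1=CC(=O)C1(C)Cl
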